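**Plan**
- Cuts: the side lactone comes off the pyrrole at its Cα–C(O) bond (then C–O); the ring-lactone methyl goes back to an α-methylene; the azepine ring is cut at N–CH2 and at the CH2–CH2 bond beside the ring CH; the cyclohexane ring is cut at pyrrole Cβ–CH and at CH(Et)–CH(pyrrole).
- Enabling feature: in the azepine ring the pyrrole N and the exocyclic carbon on the ring CH next to the pyrrole α-carbon are 1,4-related (N, Cα, CH, C). As pyrrolide N and formyl C they form a nucleophile/electrophile pair that a cyclopropylphosphonium C3 unit (electrophilic CH2, then ylide carbon) bridges in one event.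
- Forward order: bought pyrrole → acyclic Michael adduct → cyclohexanone ring by Pd enolate arylation → cis γ-lactone → azepine ring → lactone methyl → side lactone on the last free pyrrole α-C–H.
- Stereochemistry: the ring CH next to N comes from a thiourea-catalysed Michael addition (absolute control); CH(Et) and CH(CH2CO) from equilibration of the ketone to the all-equatorial isomer; the ring carbinol from equatorial hydride attack; the lactone methyl from convex-face hydrogenation; the side-chain methyl from (S)-methylsuccinic acid; the side carbinol from asymmetric transfer hydrogenation.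

Key step: step 10

Assumption: the sense of induction of the thiourea catalyst in step 4 is taken by analogy with malonate additions to aryl nitroalkenes; were it opposite, the mirror-image catalyst would be used and nothing else would change.

Step 1
Reactants: 1 dimethyl 3-oxohexanedioate
Product: 2 dimethyl 2-ethyl-3-oxohexanedioate (racemic)
Conditions: EtI, K2CO3, acetone, 56 °C
Reagents that add atoms: iodoethane (CCI)
Why: C-alkylation of a β-keto ester at its only doubly activated carbon gives the α-ethyl donor; the new stereocentre is racemic and is erased in step 7.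

Step 2
Reactants: 3 3-bromo-1H-pyrrole-2-carbaldehyde
Product: 4 3-bromo-1-(4-methylbenzenesulfonyl)-1H-pyrrole-2-carbaldehyde
Conditions: NaH, THF, 0 °C; TsCl, 0 °C → rt
Reagents that add atoms: 4-methylbenzenesulfonyl chloride (Cc1ccc(cc1)S(Cl)(=O)=O)
Why: N-sulfonylation of the pyrrolide; the sulfonyl group makes the later nitroalkene electrophilic, protects the pyrrole in the acid and Pd steps, and is removed in step 8.

Step 3
Reactants: 4 3-bromo-1-(4-methylbenzenesulfonyl)-1H-pyrrole-2-carbaldehyde
Product: 5 3-bromo-1-(4-methylbenzenesulfonyl)-2-[(E)-2-nitroethenyl]-1H-pyrrole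
Conditions: MeNO2 (solvent), NH4OAc (0.5 equiv), 90 °C
Reagents that add atoms: nitromethane (C[N+](=O)[O-])
Why: Henry reaction followed by dehydration should give the conjugated nitroalkene as the more stable E isomer.

Step 4
Reactants: 5 3-bromo-1-(4-methylbenzenesulfonyl)-2-[(E)-2-nitroethenyl]-1H-pyrrole, 2 dimethyl 2-ethyl-3-oxohexanedioate
Product: 6 dimethyl 2-{(1S)-1-[3-bromo-1-(4-methylbenzenesulfonyl)-1H-pyrrol-2-yl]-2-nitroethyl}-2-ethyl-3-oxohexanedioate (both configurations at the quaternary carbon)
Conditions: 2 (1.5 equiv), (R,R)-Takemoto catalyst {1-[3,5-bis(trifluoromethyl)phenyl]-3-[(1R,2R)-2-(dimethylamino)cyclohexyl]thiourea, 10 mol %}, toluene, rt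
Reagents that add atoms: none
Why: Bifunctional thiourea/tertiary-amine catalysed Michael addition of a 2-substituted β-keto ester to a nitroalkene, in which the thiourea binds the nitro group and the ammonium-bound enolate is delivered to one face, so that the pyrrole-bearing carbon (the later ring CH next to N) should form with S configuration (S here because the N-bearing pyrrole carbon outranks CH2NO2), while the quaternary centre is of no consequence.

Step 5
Reactants: 6 dimethyl 2-{(1S)-1-[3-bromo-1-(4-methylbenzenesulfonyl)-1H-pyrrol-2-yl]-2-nitroethyl}-2-ethyl-3-oxohexanedioate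
Product: 7 dimethyl 2-{(1R)-1-[3-bromo-1-(4-methylbenzenesulfonyl)-1H-pyrrol-2-yl]-2,2-dimethoxyethyl}-2-ethyl-3-oxohexanedioate
Conditions: NaOMe (1.05 equiv), MeOH, 0 °C; then added to H2SO4/MeOH, −45 → 0 °C
Reagents that add atoms: methanol (CO)
Why: Nef reaction run as acid solvolysis of the nitronate in methanol, which turns CH2NO2 directly into the dimethyl acetal without a free epimerizable α-aryl aldehyde; the one equivalent of methoxide is consumed by the acidic nitro group, which spares the non-enolizable β-keto ester from retro-Claisen cleavage (the descriptor changes to R only because of priorities).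

Step 6
Reactants: 7 dimethyl 2-{(1R)-1-[3-bromo-1-(4-methylbenzenesulfonyl)-1H-pyrrol-2-yl]-2,2-dimethoxyethyl}-2-ethyl-3-oxohexanedioate
Product: 8 methyl (7R)-7-(dimethoxymethyl)-6-ethyl-4-(2-methoxy-2-oxoethyl)-1-(4-methylbenzenesulfonyl)-5-oxo-4,5,6,7-tetrahydro-1H-indole-6-carboxylate (mixture at C4 and C6)
Conditions: Pd(OAc)2 (5 mol %), Xantphos (7.5 mol %), K3PO4, toluene, 100 °C
Reagents that add atoms: none
Why: Intramolecular Pd-catalysed α-arylation of a ketone enolate; the quaternary carbon on one side leaves only the CH2 on the other side of the ketone enolizable, and its coupling with the pyrrole 3-bromide closes the six-membered ring at the pyrrole β-carbon (the new stereocentre is equilibrated in step 8).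

Step 7
Reactants: 8 methyl (7R)-7-(dimethoxymethyl)-6-ethyl-4-(2-methoxy-2-oxoethyl)-1-(4-methylbenzenesulfonyl)-5-oxo-4,5,6,7-tetrahydro-1H-indole-6-carboxylate
Product: 9 methyl 2-[(7R)-7-(dimethoxymethyl)-6-ethyl-1-(4-methylbenzenesulfonyl)-5-oxo-4,5,6,7-tetrahydro-1H-indol-4-yl]acetate (mixture at C4 and C6)
Conditions: LiCl, H2O (2 equiv), DMSO, 140 °C
Reagents that add atoms: none
Why: Krapcho demethoxycarbonylation (chloride SN2 at the methyl group of the β-keto ester, then loss of CO2) removes the helper ester selectively, leaves the simple acetate ester and the acetal, and makes the CH(Et) carbon epimerizable.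

Step 8
Reactants: 9 methyl 2-[(7R)-7-(dimethoxymethyl)-6-ethyl-1-(4-methylbenzenesulfonyl)-5-oxo-4,5,6,7-tetrahydro-1H-indol-4-yl]acetate
Product: 10 methyl 2-[(4S,6R,7R)-7-(dimethoxymethyl)-6-ethyl-5-oxo-4,5,6,7-tetrahydro-1H-indol-4-yl]acetate
Conditions: Cs2CO3, MeOH/THF (1:2), 40 °C, argon
Reagents that add atoms: none
Why: Methoxide cleaves the N-sulfonyl group and, with the bulky N-substituent next to C7 gone, enolization should equilibrate both ketone α-carbons to the all-equatorial isomer (ethyl trans to the dimethoxymethyl group, acetate arm cis to ethyl across the carbonyl).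

Step 9
Reactants: 10 methyl 2-[(4S,6R,7R)-7-(dimethoxymethyl)-6-ethyl-5-oxo-4,5,6,7-tetrahydro-1H-indol-4-yl]acetate
Product: 13 (4S,5R,6R,7R)-6-ethyl-7-formyl-5-hydroxy-4,5,6,7-tetrahydro-1H-indol-4-ylacetic acid γ-lactone, via hydroxy ester alkoxide 11 (not isolated), via lactone acetal 12 (not isolated)
Conditions: LiBH(CHMeEt)3 (L-Selectride, 2.5 equiv), THF, −78 → 0 °C; then AcOH/H2O (4:1), 35 °C
Reagents that add atoms: water (O)
Why: The bulky hydride should attack the ketone from the equatorial direction to give the axial alkoxide cis to both equatorial neighbours, which lactonizes onto the adjacent acetate ester to the cis-fused γ-lactone, and mild aqueous acid then hydrolyses the acetal to the aldehyde.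

Step 10
Reactants: 13 (4S,5R,6R,7R)-6-ethyl-7-formyl-5-hydroxy-4,5,6,7-tetrahydro-1H-indol-4-ylacetic acid γ-lactone, 14 cyclopropyltriphenylphosphonium bromide
Product: 16 tetracyclic lactone in which N1 and C7 of 13 are joined as N–CH2–CH2–CH=CH–C7 (cis alkene; ring stereocentres as in 13), via phosphorus ylide 15 (not isolated)
Conditions: NaH (1.05 equiv), DMF, 0 °C; then 14 (1.3 equiv), 90 °C
Reagents that add atoms: none
Why: Proposed new method: the sodium pyrrolide of 13 should open the cyclopropane of 14 by SN2-type attack at a ring CH2 (homo-conjugate addition to the phosphonium), which makes the N–CH2 bond and leaves the charge as the non-stabilized ylide 15, whose carbon then adds to the formyl carbon and collapses through an oxaphosphetane to the ring C=C (the carbon–carbon bond beside the ring methine, kept as the σ bond after step 12) and Ph3PO. The closest known reaction type is the Schweizer annulation of the sodium salts of salicylaldehyde or pyrrole-2-carbaldehyde with vinyl- and cyclopropyltriphenylphosphonium salts; not shown so far is its use on an N–H azole whose formyl group sits on an sp3 carbon and is enolizable. The seven-membered ring is closed at carbon by the intramolecular Wittig olefination (7-exo-trig addition of the ylide carbon to C=O) after an intermolecular N-alkylation, a formal [4+3] union of the 1,4-related N/CHO pair with a 1,3 electrophile–nucleophile. No stereocentre is created: the alkene is cis by ring size, and the formyl-bearing methine, which can epimerize through the enolate, should settle with its substituent trans to ethyl (both pseudo-equatorial), as the target needs. The step needs N-alkylation in preference to C- or O-alkylation of the aldehyde enolate and olefination of the aldehyde in preference to the lactone; the planar, unhindered pyrrolide nitrogen is the better partner for SN2 opening than the tertiary enolate carbon, exactly one equivalent of NaH keeps the ylide from being quenched, and only the aldehyde is electrophilic enough and close enough for the ylide.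

Step 11
Reactants: 16 tetracyclic dihydroazepine lactone
Product: 19 α-methylene lactone (16 with C=CH2 on the lactone α-carbon), via Mannich base 17 (not isolated), via ammonium iodide 18 (not isolated)
Conditions: LiN(CHMe2)2, THF, −78 °C; Me2N=CH2+ I−, −78 °C → rt; then MeI, MeOH, rt; then aq. NaHCO3/CH2Cl2, rt
Reagents that add atoms: N,N-dimethylmethyleneiminium iodide (C=[N+](C)C.[I-]); iodomethane (CI, into intermediate 18 only)
Why: Eschenmoser α-methylenation: the lithium enolate of the lactone (the only carbonyl α-CH2) undergoes a Mannich reaction with the iminium salt, and N-methylation followed by E1cB loss of trimethylamine gives the α-methylene lactone.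

Step 12
Reactants: 19 α-methylene lactone
Product: 20 saturated tetracyclic lactone (N–CH2CH2CH2CH2–C7 ring; lactone α-carbon S with CH3 on the concave face; other stereocentres as in 13)
Conditions: H2 (3 atm), RhCl(PPh3)3 (10 mol %), benzene/EtOH (1:1), rt
Reagents that add atoms: none
Why: Homogeneous hydrogenation saturates the ring cis-alkene and adds hydrogen to the exocyclic methylene from the convex face of the cis-fused bicyclic lactone (the face of the two ring-fusion hydrogens), so the methyl should end on the concave face as required, and RhCl(PPh3)3 avoids migration of the exocyclic double bond into the ring.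

Step 13
Reactants: 21 (S)-2-methylbutanedioic acid
Product: 22 (3S)-3-methyloxolane-2,5-dione
Conditions: AcCl, 55 °C
Reagents that add atoms: none
Why: Dehydration of the 1,4-diacid to its cyclic anhydride, in which the stereocentre takes no part.

Step 14
Reactants: 22 (3S)-3-methyloxolane-2,5-dione
Product: 23 (2S)-4-(dimethylamino)-2-methyl-4-oxobutanoic acid
Conditions: Me2NH (2 M in THF, 1.05 equiv), THF, −20 °C → rt
Reagents that add atoms: dimethylamine (CNC)
Why: Aminolysis of the anhydride should occur mainly at the less hindered carbonyl remote from the methyl group, leaving the acid beside the stereocentre (the minor regioisomer is removed by crystallization).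

Step 15
Reactants: 23 (2S)-4-(dimethylamino)-2-methyl-4-oxobutanoic acid
Product: 24 methyl (2S)-4-(dimethylamino)-2-methyl-4-oxobutanoate
Conditions: MeI, K2CO3, DMF, rt
Reagents that add atoms: iodomethane (CI)
Why: SN2 O-alkylation of the carboxylate under weakly basic conditions that should not epimerize the α-stereocentre.

Step 16
Reactants: 20 saturated tetracyclic lactone, 24 methyl (2S)-4-(dimethylamino)-2-methyl-4-oxobutanoate
Product: 26 keto ester (20 bearing –C(=O)CH2CH(CH3)CO2CH3 at the free pyrrole α-carbon; S at the methyl-bearing carbon), via iminium salt 25 (not isolated)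
Conditions: 24 (1.3 equiv), POCl3 (1.3 equiv), ClCH2CH2Cl, 0 °C → rt; then 20, 60 °C; then aq. NaOAc, 60 °C
Reagents that add atoms: water (O)
Why: Vilsmeier–Haack acylation with a tertiary amide: the chloroiminium ion attacks the only free pyrrole α-position (intrinsic α-selectivity of the electron-rich N-alkylpyrrole), and hydrolysis of the iminium salt gives the 2-acylpyrrole with the methyl stereocentre, β to the reacting carbon, untouched.

Step 17
Reactants: 26 keto ester
Product: 28 target CNP0232452.1, via hydroxy ester 27 (not isolated)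
Conditions: Ru[(R,R)-TsNCH(Ph)CH(Ph)NH](η6-p-cymene) (5 mol %), 2-propanol, 30 °C; then toluene, 60 °C
Reagents that add atoms: none
Why: Noyori–Ikariya asymmetric transfer hydrogenation of the aryl ketone under neutral conditions, the (R,R) ligand being the one that gives R carbinols from aryl alkyl ketones, followed by lactonization of the γ-hydroxy ester, which removes the alcohol from the reversible hydrogen-transfer equilibrium and places pyrrolyl and methyl trans on the new lactone.

**Compound list**
1 | dimethyl 3-oxohexanedioate | COC(=O)CC(=O)CCC(=O)OC | starting material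
2 | dimethyl 2-ethyl-3-oxohexanedioate (racemic) | COC(=O)C(CC)C(=O)CCC(=O)OC | intermediate
3 | 3-bromo-1H-pyrrole-2-carbaldehyde | O=Cc1[nH]ccc1Br | starting material
4 | 3-bromo-1-(4-methylbenzenesulfonyl)-1H-pyrrole-2-carbaldehyde | O=Cc1n(S(=O)(=O)c2ccc(C)cc2)ccc1Br | intermediate
5 | 3-bromo-1-(4-methylbenzenesulfonyl)-2-[(E)-2-nitroethenyl]-1H-pyrrole | O=[N+]([O-])/C=C/c1n(S(=O)(=O)c2ccc(C)cc2)ccc1Br | intermediate
6 | dimethyl 2-{(1S)-1-[3-bromo-1-(4-methylbenzenesulfonyl)-1H-pyrrol-2-yl]-2-nitroethyl}-2-ethyl-3-oxohexanedioate (both configurations at the quaternary carbon) | COC(=O)C(CC)(C(=O)CCC(=O)OC)[C@H](c1n(S(=O)(=O)c2ccc(C)cc2)ccc1Br)C[N+](=O)[O-] | intermediate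
7 | dimethyl 2-{(1R)-1-[3-bromo-1-(4-methylbenzenesulfonyl)-1H-pyrrol-2-yl]-2,2-dimethoxyethyl}-2-ethyl-3-oxohexanedioate (both configurations at the quaternary carbon) | COC(=O)C(CC)(C(=O)CCC(=O)OC)[C@H](c1n(S(=O)(=O)c2ccc(C)cc2)ccc1Br)C(OC)OC | intermediate
8 | methyl (7R)-7-(dimethoxymethyl)-6-ethyl-4-(2-methoxy-2-oxoethyl)-1-(4-methylbenzenesulfonyl)-5-oxo-4,5,6,7-tetrahydro-1H-indole-6-carboxylate (mixture at C4 and C6) | COC(=O)C1(CC)C(=O)C(CC(=O)OC)c2ccn(S(=O)(=O)c3ccc(C)cc3)c2[C@@H]1C(OC)OC | intermediate
9 | methyl 2-[(7R)-7-(dimethoxymethyl)-6-ethyl-1-(4-methylbenzenesulfonyl)-5-oxo-4,5,6,7-tetrahydro-1H-indol-4-yl]acetate (mixture at C4 and C6) | CCC1C(=O)C(CC(=O)OC)c2ccn(S(=O)(=O)c3ccc(C)cc3)c2[C@@H]1C(OC)OC | intermediate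
10 | methyl 2-[(4S,6R,7R)-7-(dimethoxymethyl)-6-ethyl-5-oxo-4,5,6,7-tetrahydro-1H-indol-4-yl]acetate | CC[C@H]1C(=O)[C@@H](CC(=O)OC)c2cc[nH]c2[C@@H]1C(OC)OC | intermediate
11 | methyl 2-[(4S,5R,6R,7R)-7-(dimethoxymethyl)-6-ethyl-5-hydroxy-4,5,6,7-tetrahydro-1H-indol-4-yl]acetate (present as its lithium alkoxide) | CC[C@H]1[C@@H](O)[C@@H](CC(=O)OC)c2cc[nH]c2[C@@H]1C(OC)OC | intermediate
12 | (4S,5R,6R,7R)-7-(dimethoxymethyl)-6-ethyl-5-hydroxy-4,5,6,7-tetrahydro-1H-indol-4-ylacetic acid γ-lactone (cis-fused) | CC[C@H]1[C@H]2OC(=O)C[C@H]2c2cc[nH]c2[C@@H]1C(OC)OC | intermediate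
13 | (4S,5R,6R,7R)-6-ethyl-7-formyl-5-hydroxy-4,5,6,7-tetrahydro-1H-indol-4-ylacetic acid γ-lactone | CC[C@H]1[C@H]2OC(=O)C[C@H]2c2cc[nH]c2[C@@H]1C=O | intermediate
14 | cyclopropyltriphenylphosphonium bromide | [Br-].C1CC1[P+](c1ccccc1)(c1ccccc1)c1ccccc1 | starting material
15 | N-[3-(triphenylphosphoranylidene)propyl] derivative of 13 (phosphorus ylide) | CC[C@H]1[C@H]2OC(=O)C[C@H]2c2ccn(CCC=P(c3ccccc3)(c3ccccc3)c3ccccc3)c2[C@@H]1C=O | intermediate
16 | tetracyclic lactone with N1 and C7 of 13 joined as N–CH2–CH2–CH=CH–C7 (cis alkene; stereocentres as in 13) | CC[C@H]1[C@H]2OC(=O)C[C@H]2c2ccn3c2[C@@H]1C=CCC3 | intermediate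
17 | α-(dimethylaminomethyl) lactone of 16 (Mannich base, both α-epimers) | CC[C@H]1[C@H]2OC(=O)C(CN(C)C)[C@H]2c2ccn3c2[C@@H]1C=CCC3 | intermediate
18 | α-(trimethylammoniomethyl) lactone iodide from 17 | CC[C@H]1[C@H]2OC(=O)C(C[N+](C)(C)C)[C@H]2c2ccn3c2[C@@H]1C=CCC3.[I-] | intermediate
19 | α-methylene lactone (16 with C=CH2 on the lactone α-carbon) | CC[C@H]1[C@H]2OC(=O)C(=C)[C@H]2c2ccn3c2[C@@H]1C=CCC3 | intermediate
20 | saturated tetracyclic lactone (N–(CH2)4–C7 ring; lactone α-carbon S with CH3 on the concave face; other stereocentres as in 13) | CC[C@H]1[C@H]2OC(=O)[C@@H](C)[C@H]2c2ccn3c2[C@@H]1CCCC3 | intermediate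
21 | (S)-2-methylbutanedioic acid | OC(=O)C[C@H](C)C(=O)O | starting material
22 | (3S)-3-methyloxolane-2,5-dione | O=C1C[C@H](C)C(=O)O1 | intermediate
23 | (2S)-4-(dimethylamino)-2-methyl-4-oxobutanoic acid | CN(C)C(=O)C[C@H](C)C(=O)O | intermediate
24 | methyl (2S)-4-(dimethylamino)-2-methyl-4-oxobutanoate | CN(C)C(=O)C[C@H](C)C(=O)OC | intermediate
25 | iminium dichlorophosphate from 20 and 24 (pyrrole α-carbon bound to C(=N+Me2)CH2CH(CH3)CO2CH3) | CC[C@H]1[C@H]2OC(=O)[C@@H](C)[C@H]2c2cc(C(C[C@H](C)C(=O)OC)=[N+](C)C)n3c2[C@@H]1CCCC3.[O-]P(Cl)(Cl)=O | intermediate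
26 | keto ester (20 with –C(=O)CH2CH(CH3)CO2CH3 at the pyrrole α-carbon; S at the methyl-bearing carbon) | CC[C@H]1[C@H]2OC(=O)[C@@H](C)[C@H]2c2cc(C(=O)C[C@H](C)C(=O)OC)n3c2[C@@H]1CCCC3 | intermediate
27 | hydroxy ester (R carbinol of 26) | CC[C@H]1[C@H]2OC(=O)[C@@H](C)[C@H]2c2cc([C@H](O)C[C@H](C)C(=O)OC)n3c2[C@@H]1CCCC3 | intermediate
28 | CNP0232452.1 | CC[C@H]1[C@H]2OC(=O)[C@@H](C)[C@H]2c2cc([C@H]3C[C@H](C)C(=O)O3)n3c2[C@@H]1CCCC3 | target

**Count and risks**
Total steps: 17. Longest linear sequence: 13 (steps 2–12, 16, 17).

Step 10 (bears the label). The unactivated cyclopropane may open too slowly at the pyrrolide nitrogen, so that alkylation through the aldehyde enolate, aldol self-condensation, or protonation of the ylide before olefination take over. The fallback sets out from 13 and makes the two bonds one after the other by known reactions. Wittig methylenation of the aldehyde (Ph3P=CH2 from methyltriphenylphosphonium bromide and KN(SiMe3)2, THF) gives the 7-ethenyl lactone F1. N-Alkylation of its sodium salt with 4-bromobut-1-ene (NaH, DMF) gives the N-(but-3-enyl) diene F2. Ring-closing metathesis with the second-generation Grubbs catalyst (CH2Cl2, 40 °C) closes the seven-membered ring with loss of ethene and comes back to the route at 16.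

Step 4. Addition of the fully substituted enol to the hindered, twisted nitroalkene may be slow or reversible, with loss of enantioselectivity. The fallback sets out from 5 and 1, the unalkylated and far more reactive CH2 donor. The same thiourea-catalysed Michael addition gives the adduct F3. C-Ethylation at its β-keto ester carbon (K2CO3, EtI, acetone) comes back to the route at 6, and step 1 is then not needed.

Step 17. Hydride transfer to the electron-rich acylpyrrole carbonyl (a vinylogous amide) may be slow, and the pyrrolyl carbinol may ionize, which would erase the new stereocentre or lead to over-reduction. The fallback sets out from 20 and builds the carbinol by C–C bond formation instead of reduction. Vilsmeier–Haack formylation (DMF, POCl3; aq. NaOAc) gives the pyrrole α-carbaldehyde F4. Addition of the zinc homoenolate made from methyl (2R)-3-iodo-2-methylpropanoate (Zn/Cu couple, then ClTi(OCHMe2)3, THF) comes back to the route at hydroxy ester 27, formed together with its carbinol epimer. Both lactonize, and the two lactone diastereomers are separated by chromatography, 28 being one of them.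

**Further compounds**
F1 | step 10 | (4S,5R,6R,7R)-7-ethenyl-6-ethyl-5-hydroxy-4,5,6,7-tetrahydro-1H-indol-4-ylacetic acid γ-lactone | CC[C@H]1[C@H]2OC(=O)C[C@H]2c2cc[nH]c2[C@@H]1C=C
F2 | step 10 | N-(but-3-enyl) derivative of F1 | CC[C@H]1[C@H]2OC(=O)C[C@H]2c2ccn(CCC=C)c2[C@@H]1C=C
F3 | step 4 | dimethyl 2-{(1S)-1-[3-bromo-1-(4-methylbenzenesulfonyl)-1H-pyrrol-2-yl]-2-nitroethyl}-3-oxohexanedioate (both configurations at C2) | COC(=O)C(C(=O)CCC(=O)OC)[C@H](c1n(S(=O)(=O)c2ccc(C)cc2)ccc1Br)C[N+](=O)[O-]
F4 | step 17 | pyrrole α-carbaldehyde of 20 | CC[C@H]1[C@H]2OC(=O)[C@@H](C)[C@H]2c2cc(C=O)n3c2[C@@H]1CCCC3
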